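**Plan**

1. Retrosynthesis: the C2–aryl bond of the oxolane is cut last. The oxolane half is then cut at O1–C2/C2–C3 (C2 comes from CO) and at C4–C5 (crotyl unit plus aldehyde). Each arm is cut at the aryl ether C–O bond and at the carbinol–aryl bond.
2. Both aryl-arm units are the same bromide 8 (lactate → aryl ether → ketone → erythro alcohol → silyl ether). One portion is formylated, crotylated and hydroformylated to lactol 13, where the oxolane ring arises. The anomeric ester 17 of 13 is then joined at C2 to a second portion of 8, and desilylation ends the route.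
3. Enabling feature: C2 sits between ring oxygen O1 and the methyl-bearing C3. At the hemiacetal level it is the one carbon whose ester fragments to an O1-stabilised radical, and the C3 methyl next to it steers the incoming aryl–nickel to the opposite face.
4. Stereochemistry: arm C2′ from methyl (R)-lactate (Mitsunobu inversion) and C1′ by chelation-controlled reduction; C4/C5 by catalyst-controlled syn-crotylboration; C3 by equilibration next to the lactol carbon; C2 in the key step (target core 2,3-trans-3,4-trans-4,5-cis).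

Key step: step 11

Shorthand: ArT = 4-{[(1R,2S)-1-(tert-butyldimethylsilyloxy)-1-(3,4-dimethoxyphenyl)propan-2-yl]oxy}-3-methoxyphenyl. Oxolane atoms are O1, C2 (the carbon that receives the second aryl group), C3, C4, C5.

Assumption: 2, 5 and 11 are taken as purchasable reagents, and the C2 anomer mixtures of 13 and 17 are used as such because C2 becomes planar in step 11.

**Step 1**
Reactants: 1 4-bromo-2-methoxyphenol; 2 methyl (R)-lactate
Product: 3 methyl (2S)-2-(4-bromo-2-methoxyphenoxy)propanoate
Conditions: PPh3, DIAD, THF, 0 °C to rt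
Reagents that add atoms: none
Why: Mitsunobu etherification, in which the phenol displaces the activated lactate hydroxyl by SN2 with inversion, so the (R)-lactate gives the (S)-aryl ether that becomes C2′ of the arm.

**Step 2**
Reactants: 3 methyl (2S)-2-(4-bromo-2-methoxyphenoxy)propanoate
Product: 4 (2S)-2-(4-bromo-2-methoxyphenoxy)-N-methoxy-N-methylpropanamide
Conditions: MeNH(OMe)·HCl, i-PrMgCl, THF, −20 °C
Reagents that add atoms: N,O-dimethylhydroxylamine hydrochloride, CNOC.Cl
Why: Weinreb amide formation by aminolysis of the ester with the magnesium amide at low temperature, where the α-aryloxy stereocentre should not enolise and the aryl bromide is inert.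

**Step 3**
Reactants: 4 (2S)-2-(4-bromo-2-methoxyphenoxy)-N-methoxy-N-methylpropanamide; 5 3,4-dimethoxyphenylmagnesium bromide
Product: 6 (2S)-2-(4-bromo-2-methoxyphenoxy)-1-(3,4-dimethoxyphenyl)propan-1-one
Conditions: THF, 0 °C; aq. NH4Cl
Reagents that add atoms: none
Why: Weinreb ketone synthesis, in which the chelated tetrahedral magnesium adduct stops at the ketone stage and the aryl Grignard reagent does not exchange with the aryl bromide at 0 °C.

**Step 4**
Reactants: 6 (2S)-2-(4-bromo-2-methoxyphenoxy)-1-(3,4-dimethoxyphenyl)propan-1-one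
Product: 7 (1R,2S)-2-(4-bromo-2-methoxyphenoxy)-1-(3,4-dimethoxyphenyl)propan-1-ol
Conditions: Zn(BH4)2, Et2O, −20 to 0 °C
Reagents that add atoms: none
Why: Chelation-controlled (Cram chelate) hydride reduction, in which zinc bridges the carbonyl and aryloxy oxygens and hydride enters from the face of the small α-hydrogen, which should give the anti (erythro) alcohol with the new centre 1R.

**Step 5**
Reactants: 7 (1R,2S)-2-(4-bromo-2-methoxyphenoxy)-1-(3,4-dimethoxyphenyl)propan-1-ol
Product: 8 ArT–Br, tert-butyl{[(1R,2S)-2-(4-bromo-2-methoxyphenoxy)-1-(3,4-dimethoxyphenyl)propyl]oxy}dimethylsilane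
Conditions: TBSCl, imidazole, DMF, rt
Reagents that add atoms: tert-butyldimethylsilyl chloride (TBSCl), CC(C)(C)[Si](C)(C)Cl
Why: Silyl ether formation protects the benzylic hydroxyl for the organolithium, boron, rhodium and nickel steps and is removable with fluoride at the end.

**Step 6**
Reactants: 8 ArT–Br
Product: 10 ArT–CHO (4-{[(1R,2S)-1-(tert-butyldimethylsilyloxy)-1-(3,4-dimethoxyphenyl)propan-2-yl]oxy}-3-methoxybenzaldehyde), via aryllithium 9 (not isolated)
Conditions: n-BuLi, THF, −78 °C; then DMF, −78 to 0 °C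
Reagents that add atoms: N,N-dimethylformamide (DMF), CN(C)C=O
Why: Bromine–lithium exchange followed by formylation of the aryllithium with DMF (Bouveault aldehyde synthesis), the exchange being faster than any deprotonation at −78 °C.

**Step 7**
Reactants: 10 ArT–CHO; 11 (Z)-crotylboronic acid pinacol ester
Product: 12 (1S,2R)-1-ArT-2-methylbut-3-en-1-ol
Conditions: (S)-TRIP (5 mol %), 4 Å MS, toluene, −30 °C to rt
Reagents that add atoms: none
Why: Chiral phosphoric acid-catalysed crotylboration through a closed chair (Zimmerman–Traxler) transition state, in which the Z-crotyl geometry gives the syn relationship of C4 and C5 and the (S)-catalyst should direct attack to the Si face of the aldehyde, setting 1S,2R.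

**Step 8**
Reactants: 12 (1S,2R)-1-ArT-2-methylbut-3-en-1-ol
Product: 13 (3R,4R,5S)-5-ArT-3,4-dimethyloxolan-2-ol (both anomers)
Conditions: Rh(CO)2(acac) (2 mol %), Ph2POMe (10 mol %), CO/H2 (1:1, 20 bar), 4 Å MS, THF, 40 °C; then DBU (0.2 equiv), CH2Cl2, rt
Reagents that add atoms: carbon monoxide, [C-]#[O+]
Why: Directed branched-selective hydroformylation, in which the phosphinite formed reversibly from the hydroxyl and Ph2POMe delivers rhodium to the internal alkene carbon through a six-membered chelate, the γ-hydroxy aldehyde closes to the five-membered lactol, and DBU equilibrates the new C3 centre (alpha to the masked aldehyde) to the 3,4-trans isomer that avoids the all-cis array.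

**Step 9**
Reactants: 14 glyoxylic acid (monohydrate); 15 ethyl acetoacetate (2 equiv)
Product: 16 3,5-bis(ethoxycarbonyl)-2,6-dimethyl-1,4-dihydropyridine-4-carboxylic acid
Conditions: NH4OAc, EtOH/H2O, rt
Reagents that add atoms: ammonium acetate, CC(=O)[O-].[NH4+]
Why: Hantzsch dihydropyridine synthesis, in which Knoevenagel condensation, enamine formation and cyclocondensation give the 4-carboxy-1,4-dihydropyridine in one operation.

**Step 10**
Reactants: 13 (3R,4R,5S)-5-ArT-3,4-dimethyloxolan-2-ol; 16 3,5-bis(ethoxycarbonyl)-2,6-dimethyl-1,4-dihydropyridine-4-carboxylic acid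
Product: 17 (3R,4R,5S)-5-ArT-3,4-dimethyloxolan-2-yl 3,5-bis(ethoxycarbonyl)-2,6-dimethyl-1,4-dihydropyridine-4-carboxylate (both anomers)
Conditions: DCC, DMAP (cat.), CH2Cl2, 0 °C to rt
Reagents that add atoms: none
Why: Steglich esterification acylates the hemiacetal hydroxyl to the anomeric ester under neutral conditions, and the configuration at C2 is irrelevant because that carbon becomes a radical in the next step.

**Step 11**
Reactants: 17 anomeric dihydropyridine ester (1.5 equiv); 8 ArT–Br
Product: 19 (2R,3R,4R,5S)-2,5-bis(ArT)-3,4-dimethyloxolane, via C2 oxolanyl radical 18 (not isolated)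
Conditions: NiBr2·dme (10 mol %), 4,4′-di-tert-butyl-2,2′-bipyridine (12 mol %), 4CzIPN (3 mol %), K2HPO4, 1,4-dioxane, blue LEDs, 60 °C
Reagents that add atoms: none
Why: Photo-excited 4CzIPN oxidises the dihydropyridine of 17, whose aromatisation expels an alkoxycarbonyl radical that loses CO2 to give the O1-stabilised C2 radical 18; the bipyridine-ligated nickel catalyst in its zerovalent state inserts into the C–Br bond of 8, the resulting ArNiBr (divalent nickel) captures 18 to give a trivalent nickel species, reductive elimination forms the C2–aryl bond, and the reduced photocatalyst returns monovalent nickel to the zerovalent state. The closest known reaction type is the nickel/photoredox cross-coupling of anomeric dihydropyridine esters of furanoses and 2-deoxy sugars with bromoarenes (C-aryl glycosylation through glycosyl radicals). No ring is closed, since the oxolane is already in place. The only new stereocentre, C2, is set at the nickel stage: the metal with its aryl group adds to the face of the near-planar radical opposite the methyl group on the neighbouring C3, which should give the 2,3-trans (2R) product, the 1,2-trans outcome typical of furanosyl radicals, whereas a polar oxocarbenium route would be expected to place the aryl group cis to that methyl by inside attack. The step needs this facial selectivity and radical generation at C2 only, and both rest on the C3 methyl being the sole substituent next to the radical centre and on C2 being the sole acetal-level carbon of 17. The neutral, non-Lewis-acidic conditions should leave the silyl ethers and the acid-labile cis benzylic C5–O1 bond untouched.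

**Step 12**
Reactants: 19 (2R,3R,4R,5S)-2,5-bis(ArT)-3,4-dimethyloxolane
Product: 20 (2R,3R,4R,5S)-2,5-bis(4-{[(1R,2S)-1-(3,4-dimethoxyphenyl)-1-hydroxypropan-2-yl]oxy}-3-methoxyphenyl)-3,4-dimethyloxolane (target)
Conditions: TBAF, THF, 0 °C to rt
Reagents that add atoms: none
Why: Fluoride-mediated desilylation cleaves both silyl ethers under non-acidic conditions, so the benzylic C–O bonds of the oxolane and of the arms should not ionise.

**Compound list**

1 | 4-bromo-2-methoxyphenol | COc1cc(Br)ccc1O | starting material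
2 | methyl (R)-lactate | C[C@@H](O)C(=O)OC | starting material
3 | methyl (2S)-2-(4-bromo-2-methoxyphenoxy)propanoate | C[C@H](Oc1ccc(Br)cc1OC)C(=O)OC | intermediate
4 | (2S)-2-(4-bromo-2-methoxyphenoxy)-N-methoxy-N-methylpropanamide | C[C@H](Oc1ccc(Br)cc1OC)C(=O)N(C)OC | intermediate
5 | 3,4-dimethoxyphenylmagnesium bromide | COc1ccc([Mg]Br)cc1OC | starting material
6 | (2S)-2-(4-bromo-2-methoxyphenoxy)-1-(3,4-dimethoxyphenyl)propan-1-one | C[C@H](Oc1ccc(Br)cc1OC)C(=O)c1ccc(OC)c(OC)c1 | intermediate
7 | (1R,2S)-2-(4-bromo-2-methoxyphenoxy)-1-(3,4-dimethoxyphenyl)propan-1-ol | COc1ccc([C@@H](O)[C@H](C)Oc2ccc(Br)cc2OC)cc1OC | intermediate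
8 | ArT–Br, tert-butyl{[(1R,2S)-2-(4-bromo-2-methoxyphenoxy)-1-(3,4-dimethoxyphenyl)propyl]oxy}dimethylsilane | COc1ccc([C@@H](O[Si](C)(C)C(C)(C)C)[C@H](C)Oc2ccc(Br)cc2OC)cc1OC | intermediate
9 | ArT–Li, aryllithium from 8 (not isolated) | COc1ccc([C@@H](O[Si](C)(C)C(C)(C)C)[C@H](C)Oc2ccc([Li])cc2OC)cc1OC | intermediate
10 | ArT–CHO, 4-{[(1R,2S)-1-(tert-butyldimethylsilyloxy)-1-(3,4-dimethoxyphenyl)propan-2-yl]oxy}-3-methoxybenzaldehyde | COc1ccc([C@@H](O[Si](C)(C)C(C)(C)C)[C@H](C)Oc2ccc(C=O)cc2OC)cc1OC | intermediate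
11 | (Z)-crotylboronic acid pinacol ester | C/C=C\CB1OC(C)(C)C(C)(C)O1 | starting material
12 | (1S,2R)-1-ArT-2-methylbut-3-en-1-ol | COc1ccc([C@@H](O[Si](C)(C)C(C)(C)C)[C@H](C)Oc2ccc([C@@H](O)[C@H](C)C=C)cc2OC)cc1OC | intermediate
13 | (3R,4R,5S)-5-ArT-3,4-dimethyloxolan-2-ol (both anomers) | COc1ccc([C@@H](O[Si](C)(C)C(C)(C)C)[C@H](C)Oc2ccc([C@H]3OC(O)[C@H](C)[C@H]3C)cc2OC)cc1OC | intermediate
14 | glyoxylic acid | O=CC(=O)O | starting material
15 | ethyl acetoacetate | CCOC(=O)CC(C)=O | starting material
16 | 3,5-bis(ethoxycarbonyl)-2,6-dimethyl-1,4-dihydropyridine-4-carboxylic acid | CCOC(=O)C1=C(C)NC(C)=C(C(=O)OCC)C1C(=O)O | intermediate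
17 | (3R,4R,5S)-5-ArT-3,4-dimethyloxolan-2-yl 3,5-bis(ethoxycarbonyl)-2,6-dimethyl-1,4-dihydropyridine-4-carboxylate (both anomers) | COc1ccc([C@@H](O[Si](C)(C)C(C)(C)C)[C@H](C)Oc2ccc([C@H]3OC(OC(=O)C4C(C(=O)OCC)=C(C)NC(C)=C4C(=O)OCC)[C@H](C)[C@H]3C)cc2OC)cc1OC | intermediate
18 | (3R,4R,5S)-5-ArT-3,4-dimethyloxolan-2-yl radical (not isolated) | COc1ccc([C@@H](O[Si](C)(C)C(C)(C)C)[C@H](C)Oc2ccc([C@H]3O[CH][C@H](C)[C@H]3C)cc2OC)cc1OC | intermediate
19 | (2R,3R,4R,5S)-2,5-bis(ArT)-3,4-dimethyloxolane | COc1ccc([C@@H](O[Si](C)(C)C(C)(C)C)[C@H](C)Oc2ccc([C@H]3O[C@@H](c4ccc(O[C@@H](C)[C@H](O[Si](C)(C)C(C)(C)C)c5ccc(OC)c(OC)c5)c(OC)c4)[C@H](C)[C@H]3C)cc2OC)cc1OC | intermediate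
20 | (2R,3R,4R,5S)-2,5-bis(4-{[(1R,2S)-1-(3,4-dimethoxyphenyl)-1-hydroxypropan-2-yl]oxy}-3-methoxyphenyl)-3,4-dimethyloxolane | COc1ccc([C@@H](O)[C@H](C)Oc2ccc([C@H]3O[C@@H](c4ccc(O[C@@H](C)[C@H](O)c5ccc(OC)c(OC)c5)c(OC)c4)[C@H](C)[C@H]3C)cc2OC)cc1OC | target

**Step count and risks**

Total step count: 12. Longest linear sequence: 11 steps (steps 1 to 8, then 10, 11 and 12, from 1 to 20); step 9 is a one-step side branch.

The three steps most likely to fail:

Step 11. The capture of radical 18 by nickel may show poor facial selectivity. Radical 18 may also fragment by opening of the C5–O1 bond, or the nickel alkyl may lose a β-hydrogen to give an enol ether. The fallback makes the same C2–aryl bond by a polar, stereoconvergent ring closure. It sets out from lactol 13 and returns at 19. NaBH4 in MeOH opens 13 to (2R,3R,4S)-4-ArT-2,3-dimethylbutane-1,4-diol F1. TESCl and imidazole give the bis(triethylsilyl) ether F2. Swern oxidation, which converts a primary triethylsilyl ether directly into the aldehyde and leaves the secondary one, gives (2R,3R,4S)-4-ArT-2,3-dimethyl-4-(triethylsilyloxy)butanal F3. Aryllithium 9 (from 8 and n-BuLi, THF, −78 °C) adds to F3 to give (2R,3R,4S)-1,4-bis(ArT)-2,3-dimethyl-4-(triethylsilyloxy)butan-1-ol F4 as a mixture at the new carbinol. MsCl and Et3N in CH2Cl2 at 0 °C then activate this only free hydroxyl. The para-alkoxybenzylic cation that forms is closed by the C5 silyl ether oxygen with loss of the triethylsilyl group. Closure should occur trans to the C3 methyl whatever the carbinol configuration, giving 19.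

Step 8. Branched regiocontrol may be lost, so that the linear aldehyde closes to a six-membered lactol, or the alkene may be isomerised or hydrogenated. The fallback builds C2 and the C3 methyl separately, from 12 back to 13. Hydroboration with 9-BBN followed by NaOH/H2O2 gives (1S,2R)-1-ArT-2-methylbutane-1,4-diol F5. TEMPO with PhI(OAc)2 oxidises the primary alcohol and closes the lactone (4R,5S)-5-ArT-4-methyloxolan-2-one F6. LiN(SiMe3)2 and then MeI in THF at −78 °C methylate the enolate on the face opposite the C4 methyl to give (3R,4R,5S)-5-ArT-3,4-dimethyloxolan-2-one F7. i-Bu2AlH in CH2Cl2 at −78 °C reduces F7 to 13.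

Step 4. Ketone 6 may lose the lactate-derived configuration by enolisation before it is reduced, or chelation control may be incomplete. The fallback avoids the ketone, from 3 back to 7. i-Bu2AlH in toluene at −78 °C reduces ester 3 to (2S)-2-(4-bromo-2-methoxyphenoxy)propanal F8. The aryltitanium reagent made from 5 and ClTi(Oi-Pr)3 then adds under non-chelation (polar Felkin–Anh) control, with the aryl group entering anti to the aryloxy group, to give 7 directly.

**Further compounds**

F1 | step 11 | (2R,3R,4S)-4-ArT-2,3-dimethylbutane-1,4-diol | COc1ccc([C@@H](O[Si](C)(C)C(C)(C)C)[C@H](C)Oc2ccc([C@@H](O)[C@H](C)[C@@H](C)CO)cc2OC)cc1OC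
F2 | step 11 | (2R,3R,4S)-4-ArT-2,3-dimethyl-1,4-bis(triethylsilyloxy)butane | COc1ccc([C@@H](O[Si](C)(C)C(C)(C)C)[C@H](C)Oc2ccc([C@@H](O[Si](CC)(CC)CC)[C@H](C)[C@@H](C)CO[Si](CC)(CC)CC)cc2OC)cc1OC
F3 | step 11 | (2R,3R,4S)-4-ArT-2,3-dimethyl-4-(triethylsilyloxy)butanal | COc1ccc([C@@H](O[Si](C)(C)C(C)(C)C)[C@H](C)Oc2ccc([C@@H](O[Si](CC)(CC)CC)[C@H](C)[C@@H](C)C=O)cc2OC)cc1OC
F4 | step 11 | (2R,3R,4S)-1,4-bis(ArT)-2,3-dimethyl-4-(triethylsilyloxy)butan-1-ol (both C1 epimers) | COc1ccc([C@@H](O[Si](C)(C)C(C)(C)C)[C@H](C)Oc2ccc([C@@H](O[Si](CC)(CC)CC)[C@H](C)[C@@H](C)C(O)c4ccc(O[C@@H](C)[C@H](O[Si](C)(C)C(C)(C)C)c5ccc(OC)c(OC)c5)c(OC)c4)cc2OC)cc1OC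
F5 | step 8 | (1S,2R)-1-ArT-2-methylbutane-1,4-diol | COc1ccc([C@@H](O[Si](C)(C)C(C)(C)C)[C@H](C)Oc2ccc([C@@H](O)[C@H](C)CCO)cc2OC)cc1OC
F6 | step 8 | (4R,5S)-5-ArT-4-methyloxolan-2-one | COc1ccc([C@@H](O[Si](C)(C)C(C)(C)C)[C@H](C)Oc2ccc([C@H]3OC(=O)C[C@H]3C)cc2OC)cc1OC
F7 | step 8 | (3R,4R,5S)-5-ArT-3,4-dimethyloxolan-2-one | COc1ccc([C@@H](O[Si](C)(C)C(C)(C)C)[C@H](C)Oc2ccc([C@H]3OC(=O)[C@H](C)[C@H]3C)cc2OC)cc1OC
F8 | step 4 | (2S)-2-(4-bromo-2-methoxyphenoxy)propanal | C[C@H](Oc1ccc(Br)cc1OC)C=O
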